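The numbers of this flask are those of an exercise; what happens was integrated by code.

The target is what I wanted, and it has one rival: dissolved starting material either meets reagent and becomes target, or turns into side product on its own.

solid substrate 0.35 M; reagent 1.80 equiv; time 30 min

    solid substrate ⇌ starting material, rate k1*(cs1 - [starting material]) while solid is left; crystals form when [starting material] > cs1 (cs1 = 0.26 M, k1 = 0.010 s⁻¹)
    starting material + reagent → target (k2 = 0.0032 L mol⁻¹ s⁻¹)
    starting material → side product (k3 = 0.0011 s⁻¹)

- as a solid, counted per litre of solution: solid substrate
- at the start none of the solid substrate is in solution
- starting material means what is dissolved; the solid is not counted in it
- run time (flask): 30 min

1. the target standing at 30 min, as a percentage of the solid substrate charged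
2. concentration of starting material in solution at 30 min, in percent of saturation

So I counted how one turnover of starting material splits. Both rates carry c(starting material), which cancels. What remains is the rate constant of the reagent path times c(reagent), divided by the rate constant of the lone path: the split number 1.83, a selectivity factor, here taken with reagent as charged. It counts the molecules going to target for each one going to side product, so I gave target that number over one plus that number, or 64.7% of the charge.

One number was not enough: that much target would use 35.9% of the reagent. With reagent midway between start and end, the number falls to 1.50 and the share to 60.1%. At that reagent level, dissolved starting material turns over 4.96 times in 30 min, more than once, so I counted the split as finished and expected c(starting material) to stand far below saturation at the end.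

The forecast, holding that “it is a batch reaction” once the solid is gone, gave 59.4% and 1.85%. The flask gave 59.3% and 1.85%.

At 30.0 min the reagent path in this flask used starting material 1.2 times as fast as the lone path, which is the split number with 67% of the reagent left, 1.23. That ratio is lower than the split number with reagent as charged but still above one, and target stood at 59.3% against 39.3% of side product.

In a second flask, the same but with 0.450 equiv of reagent, the split number is 0.458, below one. There the share with reagent as charged is 31.4%, and the midway reagent brings the number to 0.298 and the share to 23.0%. That second flask gave 22.4% of target and 67.8% of side product at 30.0 min.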